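**One step.** In a one-step world with partner in excess (pseudo-first-order), the logarithm of free starting material falls on one straight line, and a single half-life counts the whole run.

the same everywhere: starting material 10 mM

|  | partner | remark | time |
|---|---|---|---|
| north-east | 13 mM | run made earlier |  |
| west | 19 mM | run made earlier |  |
| south-west | 23 mM | run made earlier |  |
| eta | 15.0 mM |  | 12 min |
| epsilon | 30.0 mM |  | 12 min |

| run | time / min | starting material / % | bis adduct / % |
|---|---|---|---|
| north-east | 0.500 | 68.3 | 0.4 |
| north-east | 1.50 | 40.9 | 0.2 |
| north-east | 3.00 | 31.0 | 0.5 |
| north-east | 4.00 | 27.4 | 0.4 |
| north-east | 6.00 | 23.9 | 1.0 |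
| west | 0.500 | 57.2 | 0 |
| west | 1.50 | 29.3 | 0.5 |
| west | 3.00 | 21.3 | 1.7 |
| west | 4.00 | 18.4 | 1.5 |
| west | 6.00 | 13.8 | 1.0 |
| south-west | 0.500 | 50.3 | 0 |
| south-west | 1.50 | 25.0 | 0 |
| south-west | 3.00 | 18.5 | 1.6 |
| south-west | 4.00 | 14.9 | 0.1 |
| south-west | 6.00 | 10.5 | 0.9 |

(scatter of a reading: 0.5 percentage points)

- a reading of starting material is of its free form alone

1. part of the starting material that has reacted at the end, eta
2. part of the starting material that has reacted at the end, epsilon
3. what raising the concentration of partner from its lowest to its highest value here does to the part of the starting material that has reacted (changes below 5 percentage points count as none) (no change / it rises / it falls)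

**The books.** I kept a ledger of starting material, the limiting reagent, at 10 mM against at least 13 mM of partner. In the south-west run at 6.00 min, 10.5% stood free and 0.9% as bis adduct, so 88.6% sat in forms I could not read. Reacted means the charge less the free entry, so those forms count as reacted.

**Two stretches.** The free entry bent. In the south-west run its logarithm fell at 1.37 /min at first, but at 0.189 /min from 3.00 min to 6.00 min. Over that same tail the north-east run read 0.0867 /min. A straight line in partner charge through these two readings gives 0.148 /min for the west run, which read 0.145 /min.

**My reckoning.** For eta that line makes the tail half-life, the time free starting material takes to halve on the slow stretch, 6.47 min. Extrapolated to epsilon, it is 2.66 min. The logarithms of the readings at 6.00 min give 20.3% free for eta and 5.90% for epsilon. The remaining 6.00 min are 0.927 half-lives for eta and 2.25 for epsilon. That closes the books at 89.3% reacted for eta and 98.8% for epsilon, so the part reacted rises.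

**Forecast, result.** The forecast, below my figures, gave 83% for eta and 94% for epsilon from “a rapid reversible adduct”, and its answer on raising the partner was: it rises. The flasks gave 91.3% and 99.7%, and their answer on raising the partner was: it rises, a change of 8.5 percentage points.

    single product → side product (k = 0.00360 /s)
    starting material + released group ⇌ idle adduct, settled at all times (K = 6000 /M)
    starting material + partner → single product + released group (k = 0.560 /M/s)
    partner + bis adduct → triple product + released group (k = 0.770 /M/s)
    partner + single product → bis adduct + released group (k = 0.0220 /M/s)
    released group → by-product carried off (k = 0.210 /s)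

**Tail counted.** In eta, free starting material fell from 19.4% at 6.00 min to 8.72% at 12.0 min, a tail half-life of 5.21 min against my 6.47 min, and longer than the 1.4 min of the step from starting material and partner alone at eta's charged concentrations. Counting my epsilon tail half-life of 2.66 min back from my 5.90% gives 12.9% free in the same epsilon flask read at 3.0 min, where 13.7% stood free.

(Readings and results were generated by integration for an exercise; scatter was added.)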